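The runs come from a simulation from invented constants, and the scatter is random.

By 1.50 min the midnight run on this very flask shows 31% target with 1% substrate left, so nearly all of the substrate has reacted and about a third of it stands as target.

- midnight: substrate 0.50 M; partner 1 M; the very flask that is asked about, followed so far
- flask: substrate 0.50 M; partner 1.00 M; time 30 min

- midnight (time / min: target / %, substrate / %): 0.417: 30, 13; 0.833: 31, 4; 1.50: 31, 1; 3.00: 33, 2; 6.00: 27, 2; 12.0: 20, 1

(each reading ± 1.5 percentage points)



1. time up to 30 min at which target stands highest
2. the amount of target, in percent of the substrate charged, at that time

That reading gives 0.456 for the odds of target, meaning substrate turned into target over substrate turned into anything else. This is a selectivity in plain form, and it carries the scatter of the readings.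

Two chemists dispute where the top lies. The first treats the fast stage as over and lets the odds give the height. Substrate falls at 2.83 min⁻¹ between the first two readings, while target later falls at only 0.0556 min⁻¹, far slower. So she puts the top near the end of the substrate. The second trusts the highest reading, 33% at 3.00 min, and says target is still creeping up. Yet his rise is 2 percentage points, against a scatter of 1.5 points on each reading.

The forecast sides with the first: 1.5 min and 32%, since “The maximum falls where formation equals loss”.

The simulation gives 1.52 min and 33.4%, so the first chemist wins. The second keeps a region: up to 3.02 min, at least 95.0% of the best still stands.

    substrate + partner → target (k = 2.20 L mol⁻¹ min⁻¹)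
    partner → decomposed reagent (k = 0.240 min⁻¹)
    2 substrate → side product (k = 8.90 L mol⁻¹ min⁻¹)
    target ⇌ isomer of the product (K = 2.60, k = 0.0620 min⁻¹)

Target's step goes with substrate to the first power and the side product's with its square, so at a given partner the ratio of their rates runs inversely with the substrate present at that moment, and that substrate falls during the run. At the top of this flask the simulation's odds are 0.514. With the side-product step removed, the top rises from 33.4% to 82.1%. For a neighbour flask charged with 0.12 M of substrate, scaling the odds by the charge is a rough guess of 1.90, a share of 65.5%, and that neighbour's simulated top is lower, at 60.5%.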